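Ring A of the target (C4a, C5, C6, C7, C8, C8a; chromane numbering) is a hexasubstituted phloroglucinol at the trione level whose three oxygens must be told apart. Everything rests on making it as an arene by a Danheiser benzannulation: a 3-siloxycyclobutenone (C6, C7, C8, C8a) and a siloxyalkyne (C4a, C5) combine in a pericyclic cascade that forms C5–C6 and C4a–C8a and leaves the C8a oxygen as the only free phenol. That phenol carries the cis-pyranone (ring B); the arene is finally dearomatised at C8 by palladium-mediated transfer of the side-chain ester's own dimethylallyl group.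

Key step: step 11

Assumption: the target is treated as the C7-keto/C5-enol tautomer drawn; other tautomers of this enolised tricarbonyl array are the same compound.
Remark on names: Cb = (1S,3R)-2,2-dimethyl-3-(prop-1-en-2-yl)cyclobutyl; DMA = 2-methylbut-3-en-2-yl (1,1-dimethylallyl); TIPS = triisopropylsilyl. Ring positions of precursors are given in the chromane numbering of the target (O1, C2, C3, C4, C4a, C5, C6, C7, C8, C8a).

Step 1
Reactants: 1 (1R,5R)-α-pinene
Product: 2 cis-pinonic acid [2-((1S,3S)-3-acetyl-2,2-dimethylcyclobutyl)acetic acid]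
Conditions: RuCl3·xH2O (2 mol %), NaIO4 (4 equiv), MeCN/EtOAc/H2O, 0 °C → rt
Reagents that add atoms: sodium periodate, [Na+].[O-]I(=O)(=O)=O
Why: Oxidative cleavage of the trisubstituted alkene by RuO4 made in situ gives the methyl ketone and the acid, so both cyclobutane stereocentres come cis from the chiral pool.

Step 2
Reactants: 2 cis-pinonic acid
Product: 3 2-[(1S,3R)-2,2-dimethyl-3-(prop-1-en-2-yl)cyclobutyl]acetic acid (CbCH2CO2H)
Conditions: Ph3PCH3Br (2.5 equiv), KOtBu (2.5 equiv), THF, 0 °C → rt; aq. HCl work-up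
Reagents that add atoms: methyltriphenylphosphonium bromide, C[P+](c1ccccc1)(c1ccccc1)c1ccccc1.[Br-]
Why: Wittig methylenation of the methyl ketone runs on the carboxylate salt, and the ketone should be consumed at 0 °C before its α-centre can epimerise.

Step 3
Reactants: 3 CbCH2CO2H
Product: 5 1-diazo-3-Cb-propan-2-one, via acid chloride 4 (not isolated)
Conditions: 1-chloro-N,N,2-trimethylprop-1-en-1-amine, CH2Cl2, 0 °C; then CH2N2 (2.5 equiv), Et2O, 0 °C
Reagents that add atoms: diazomethane, C=[N+]=[N-]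
Why: Acylation of diazomethane by the acid chloride (first half of an Arndt–Eistert sequence) gives the α-diazoketone, the chloroenamine making the acid chloride without HCl that could add to the isopropenyl group.

Step 4
Reactants: 6 2-methylbut-3-en-2-ol; 7 bromoacetyl bromide
Product: 8 DMA bromoacetate (2-methylbut-3-en-2-yl 2-bromoacetate)
Conditions: 2,6-lutidine, CH2Cl2, 0 °C
Reagents that add atoms: none
Why: O-acylation of the tertiary allylic alcohol gives a hindered ester that behaves like a tert-butyl ester until the last step, where it becomes the prenyl donor.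

Step 5
Reactants: 9 (R)-4-benzyl-1,3-oxazolidin-2-one; 10 pentanoyl chloride
Product: 11 (R)-4-benzyl-3-pentanoyl-1,3-oxazolidin-2-one
Conditions: n-BuLi, THF, −78 °C; then 10
Reagents that add atoms: none
Why: N-acylation of the lithiated oxazolidinone auxiliary is routine.

Step 6
Reactants: 11 N-pentanoyl oxazolidinone; 8 DMA bromoacetate
Product: 12 DMA (3S)-3-{[(4R)-4-benzyl-2-oxo-1,3-oxazolidin-3-yl]carbonyl}hexanoate
Conditions: NaN(SiMe3)2, THF, −78 °C; then 8, −78 → −45 °C
Reagents that add atoms: none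
Why: Evans alkylation: the chelated Z-sodium enolate is alkylated on the face opposite the benzyl group, which sets the (S) centre of the C6 side chain.

Step 7
Reactants: 12 alkylated imide
Product: 13 1-methyl 4-DMA (2S)-2-propylbutanedioate
Conditions: MeMgBr (1.3 equiv), MeOH, CH2Cl2, 0 °C
Reagents that add atoms: methanol, CO
Why: Transesterification by methoxymagnesium bromide releases the auxiliary without epimerisation and spares the hindered tertiary ester, so the two carboxyl ends are differentiated.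

Step 8
Reactants: 13 mixed succinate
Product: 15 DMA (3S)-3-propyl-5-(triisopropylsilyloxy)pent-4-ynoate, via lithium ynolate 14 (not isolated)
Conditions: CH2Br2, lithium 2,2,6,6-tetramethylpiperidide, THF, −78 °C; 13; LiN(SiMe3)2; n-BuLi, −78 → 0 °C; iPr3SiOTf, −78 °C → rt
Reagents that add atoms: dibromomethane, BrCBr; triisopropylsilyl trifluoromethanesulfonate, CC(C)[Si](OS(=O)(=O)C(F)(F)F)(C(C)C)C(C)C
Why: Kowalski ester homologation: LiCHBr2 adds only to the unhindered methyl ester, the carbenoid rearranges to the ynolate with retention at the migrating stereocentre, and the bulky silyl triflate traps the ynolate on oxygen.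

Step 9
Reactants: 5 diazoketone; 15 siloxyalkyne
Product: 17 DMA (3S)-3-[3-(CbCH2)-4-oxo-2-(triisopropylsilyloxy)cyclobut-1-en-1-yl]hexanoate (both epimers at the ring CH), via alkylketene 16 (not isolated)
Conditions: hν (LED, 390 nm), CH2Cl2, rt, slow addition of 5 to 15
Reagents that add atoms: none
Why: Photochemical Wolff rearrangement gives the alkylketene, which adds the siloxyalkyne in a regioselective [2+2] cycloaddition (ketene carbonyl carbon to the alkyne carbon remote from oxygen); the new ring stereocentre is left uncontrolled because step 11 erases it.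

Step 10
Reactants: 18 acetylene
Product: 20 ethynyl triisopropylsilyl ether, via lithium ethynolate 19 (not isolated)
Conditions: n-BuLi (1.0 equiv), THF, −78 °C; t-BuOOH/LiN(SiMe3)2, −78 → 0 °C; iPr3SiOTf, −78 °C
Reagents that add atoms: tert-butyl hydroperoxide, CC(C)(C)OO; triisopropylsilyl trifluoromethanesulfonate, CC(C)[Si](OS(=O)(=O)C(F)(F)F)(C(C)C)C(C)C
Why: Oxidation of the lithium acetylide by lithium tert-butyl peroxide (ynolate synthesis from a terminal alkyne) and O-silylation with the bulky triflate give the parent silyl ynol ether.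

Step 11
Reactants: 17 siloxycyclobutenone; 20 ethynyl triisopropylsilyl ether
Product: 25 DMA (3S)-3-[3-(CbCH2)-4-hydroxy-2,6-bis(triisopropylsilyloxy)phenyl]hexanoate, via vinylketene 21 (not isolated), via vinylcyclobutenone 22 (not isolated), via dienylketene 23 (not isolated), via cyclohexadienone 24 (not isolated)
Conditions: toluene, 85 °C, sealed tube, 20 (1.5 equiv)
Reagents that add atoms: none
Why: Heating opens cyclobutenone 17 by 4π-electrocyclic ring opening to vinylketene 21, whose ketene C=C bond adds the siloxyalkyne in a regioselective [2+2] cycloaddition (ketene carbonyl carbon C8a to the nucleophilic CH carbon C4a, ketene α-carbon C6 to the oxygen-bearing carbon C5) to give 22, and a second 4π opening gives dienylketene 23, which closes to dienone 24 and tautomerises to phenol 25. The closest known reaction is the Danheiser benzannulation in its variant that joins a 3-siloxycyclobutenone to a siloxyalkyne. The four-membered ring of 22 is closed by the [2+2] cycloaddition and is transient, and ring A is closed in the 6π-electrocyclic mode (C8–C8a). No stereocentre is formed: the uncontrolled ring stereocentre of 17 becomes the sp2 carbon C8, so both epimers converge on one product, and the side-chain and cyclobutane centres lie outside the reacting π-system. The step needs regioselectivity in the [2+2] event, which the polarisation of the ynol ether secures, and chemoselectivity for the alkyne over the isolated alkenes and esters, which their low reactivity toward ketenes secures. The result should be a hexasubstituted arene in which only the former ketene oxygen on C8a is a free hydroxyl, the C5 and C7 oxygens being silylated.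

Step 12
Reactants: 26 methyl (S)-3-hydroxybutanoate
Product: 27 methyl (2S,3S)-3-hydroxy-2-methylbutanoate
Conditions: LiN(iPr)2 (2.2 equiv), THF, −78 → −20 °C; MeI, DMPU, −78 → 0 °C
Reagents that add atoms: iodomethane, CI
Why: Fráter–Seebach alkylation: the chelated dianion is methylated anti to the C3 methyl group, which sets the anti (2S,3S) relationship.

Step 13
Reactants: 27 anti hydroxy ester
Product: 28 (2S,3S)-3-hydroxy-N-methoxy-N,2-dimethylbutanamide
Conditions: MeNH(OMe)·HCl, i-PrMgCl (3.0 equiv), THF, −20 → 0 °C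
Reagents that add atoms: N,O-dimethylhydroxylamine hydrochloride, CNOC.Cl
Why: Magnesium-amide aminolysis of the ester gives the Weinreb amide without touching either stereocentre.

Step 14
Reactants: 25 phenol
Product: 29 DMA (3S)-3-[3-bromo-5-(CbCH2)-4-hydroxy-2,6-bis(triisopropylsilyloxy)phenyl]hexanoate
Conditions: N-bromosuccinimide (1.0 equiv), CH2Cl2, −78 °C
Reagents that add atoms: N-bromosuccinimide, BrN1C(=O)CCC1=O
Why: Electrophilic bromination goes to C4a, the only unsubstituted position of the very electron-rich ring, and should be far faster at −78 °C than attack on the isolated alkenes.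

Step 15
Reactants: 29 bromophenol; 28 Weinreb amide
Product: 31 DMA (3S)-3-[3-(CbCH2)-4-hydroxy-5-((2S,3S)-3-hydroxy-2-methylbutanoyl)-2,6-bis(triisopropylsilyloxy)phenyl]hexanoate, via dilithio aryl species 30 (not isolated)
Conditions: 29, t-BuLi (3.0 equiv), THF, −78 °C; then 28 pre-treated with i-PrMgCl (1.0 equiv), −78 → −20 °C; aq. NH4Cl
Reagents that add atoms: none
Why: Bromine–lithium exchange on the lithium phenoxide gives an aryllithium that adds once to the Weinreb amide through a stable chelated tetrahedral intermediate, so the anti β-hydroxy ketone forms with both stereocentres of 28 untouched.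

Step 16
Reactants: 31 hydroxy ketone
Product: 32 DMA (3S)-3-[(2R,3S)-8-(CbCH2)-2,3-dimethyl-4-oxo-5,7-bis(triisopropylsilyloxy)-3,4-dihydro-2H-chromen-6-yl]hexanoate
Conditions: PPh3, DIAD, THF, 0 °C → rt
Reagents that add atoms: none
Why: Intramolecular Mitsunobu etherification: the only free phenol (the C8a oxygen) displaces the activated secondary alcohol with inversion at C2, which turns the anti aldol unit into the cis-(2R,3S)-2,3-dimethylchromanone.

Step 17
Reactants: 32 bis-silyl chromanone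
Product: 33 DMA (3S)-3-[(2R,3S)-8-(CbCH2)-5,7-dihydroxy-2,3-dimethyl-4-oxo-3,4-dihydro-2H-chromen-6-yl]hexanoate
Conditions: Bu4NF (2.2 equiv), AcOH (2.2 equiv), THF, 0 °C
Reagents that add atoms: none
Why: Buffered fluoride cleaves the two aryl silyl ethers, the hindered tertiary ester survives, and the acetic acid suppresses base-mediated epimerisation at C3.

Step 18
Reactants: 33 chromanone diol
Product: 35 target (3S)-3-[(2R,3S,8R)-8-(CbCH2)-5-hydroxy-2,3-dimethyl-8-(3-methylbut-2-en-1-yl)-4,7-dioxo-3,4,7,8-tetrahydro-2H-chromen-6-yl]hexanoic acid, via seco acid 34 (not isolated)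
Conditions: Pd2(dba)3·CHCl3 (2.5 mol %), (1R,2R)-N,N′-bis[2-(diphenylphosphanyl)benzoyl]cyclohexane-1,2-diamine (7.5 mol %), Et3N (1.5 equiv), THF, 0 °C → rt; aq. citric acid work-up
Reagents that add atoms: none
Why: Tsuji–Trost dearomative prenylation in which zerovalent palladium ionises the 1,1-dimethylallyl ester to the carboxylate of 34 and a π-prenylpalladium cation, which the C7 phenoxide attacks through C8 at the unsubstituted allyl terminus; C8 should be preferred over C6 because it carries a primary rather than an α-branched alkyl group, O-prenylation is reversible under palladium, and the (8R) configuration is to be set by the chiral pocket of the ligand as in palladium-catalysed asymmetric allylic dearomatisation of naphthols.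

Compound list
1 | (1R,5R)-α-pinene | CC1=CC[C@@H]2C[C@H]1C2(C)C | starting material
2 | cis-pinonic acid, 2-[(1S,3S)-3-acetyl-2,2-dimethylcyclobutyl]acetic acid | OC(=O)C[C@@H]1C[C@H](C(C)=O)C1(C)C | intermediate
3 | 2-[(1S,3R)-2,2-dimethyl-3-(prop-1-en-2-yl)cyclobutyl]acetic acid | OC(=O)C[C@@H]1C[C@H](C(C)=C)C1(C)C | intermediate
4 | 2-[(1S,3R)-2,2-dimethyl-3-(prop-1-en-2-yl)cyclobutyl]acetyl chloride | ClC(=O)C[C@@H]1C[C@H](C(C)=C)C1(C)C | intermediate
5 | 1-diazo-3-[(1S,3R)-2,2-dimethyl-3-(prop-1-en-2-yl)cyclobutyl]propan-2-one | [N-]=[N+]=CC(=O)C[C@@H]1C[C@H](C(C)=C)C1(C)C | intermediate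
6 | 2-methylbut-3-en-2-ol | C=CC(C)(C)O | starting material
7 | bromoacetyl bromide | BrCC(Br)=O | starting material
8 | 2-methylbut-3-en-2-yl 2-bromoacetate | BrCC(=O)OC(C)(C)C=C | intermediate
9 | (R)-4-benzyl-1,3-oxazolidin-2-one | O=C1N[C@H](Cc2ccccc2)CO1 | starting material
10 | pentanoyl chloride | CCCCC(Cl)=O | starting material
11 | (R)-4-benzyl-3-pentanoyl-1,3-oxazolidin-2-one | CCCCC(=O)N1[C@H](Cc2ccccc2)COC1=O | intermediate
12 | 2-methylbut-3-en-2-yl (3S)-3-{[(4R)-4-benzyl-2-oxo-1,3-oxazolidin-3-yl]carbonyl}hexanoate | CCC[C@@H](CC(=O)OC(C)(C)C=C)C(=O)N1[C@H](Cc2ccccc2)COC1=O | intermediate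
13 | 1-methyl 4-(2-methylbut-3-en-2-yl) (2S)-2-propylbutanedioate | COC(=O)[C@@H](CCC)CC(=O)OC(C)(C)C=C | intermediate
14 | lithium ynolate of the homologated ester (lithium (3S)-5-(2-methylbut-3-en-2-yloxy)-5-oxo-3-propylpent-1-yn-1-olate) | [Li+].[O-]C#C[C@@H](CCC)CC(=O)OC(C)(C)C=C | intermediate
15 | 2-methylbut-3-en-2-yl (3S)-3-propyl-5-(triisopropylsilyloxy)pent-4-ynoate | CC(C)[Si](OC#C[C@@H](CCC)CC(=O)OC(C)(C)C=C)(C(C)C)C(C)C | intermediate
16 | alkylketene, 3-[(1S,3R)-2,2-dimethyl-3-(prop-1-en-2-yl)cyclobutyl]prop-1-en-1-one | O=C=CC[C@@H]1C[C@H](C(C)=C)C1(C)C | intermediate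
17 | 2-methylbut-3-en-2-yl (3S)-3-[3-(CbCH2)-4-oxo-2-(triisopropylsilyloxy)cyclobut-1-en-1-yl]hexanoate, both epimers at the ring CH | O=C1C([C@@H](CCC)CC(=O)OC(C)(C)C=C)=C(O[Si](C(C)C)(C(C)C)C(C)C)C1C[C@@H]2C[C@H](C(C)=C)C2(C)C | intermediate
18 | acetylene | C#C | starting material
19 | lithium ethynolate | [Li+].[O-]C#C | intermediate
20 | ethynyl triisopropylsilyl ether | C#CO[Si](C(C)C)(C(C)C)C(C)C | intermediate
21 | vinylketene from ring opening of 17 (C8a=C6 ketene, C7(OTIPS)=C8 alkene) | O=C=C([C@@H](CCC)CC(=O)OC(C)(C)C=C)C(O[Si](C(C)C)(C(C)C)C(C)C)=CC[C@@H]1C[C@H](C(C)=C)C1(C)C | intermediate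
22 | 4-vinylcyclobutenone from [2+2] of 21 and 20 (ring C8a, C4a, C5, C6) | O=C1C=C(O[Si](C(C)C)(C(C)C)C(C)C)C1([C@@H](CCC)CC(=O)OC(C)(C)C=C)C(O[Si](C(C)C)(C(C)C)C(C)C)=CC[C@@H]2C[C@H](C(C)=C)C2(C)C | intermediate
23 | dienylketene from ring opening of 22 | O=C=CC(O[Si](C(C)C)(C(C)C)C(C)C)=C([C@@H](CCC)CC(=O)OC(C)(C)C=C)C(O[Si](C(C)C)(C(C)C)C(C)C)=CC[C@@H]1C[C@H](C(C)=C)C1(C)C | intermediate
24 | cyclohexa-2,4-dienone, keto tautomer of 25 | O=C1C=C(O[Si](C(C)C)(C(C)C)C(C)C)C([C@@H](CCC)CC(=O)OC(C)(C)C=C)=C(O[Si](C(C)C)(C(C)C)C(C)C)C1C[C@@H]2C[C@H](C(C)=C)C2(C)C | intermediate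
25 | 2-methylbut-3-en-2-yl (3S)-3-[3-(CbCH2)-4-hydroxy-2,6-bis(triisopropylsilyloxy)phenyl]hexanoate | Oc1cc(O[Si](C(C)C)(C(C)C)C(C)C)c([C@@H](CCC)CC(=O)OC(C)(C)C=C)c(O[Si](C(C)C)(C(C)C)C(C)C)c1C[C@@H]2C[C@H](C(C)=C)C2(C)C | intermediate
26 | methyl (S)-3-hydroxybutanoate | O[C@@H](C)CC(=O)OC | starting material
27 | methyl (2S,3S)-3-hydroxy-2-methylbutanoate | O[C@@H](C)[C@H](C)C(=O)OC | intermediate
28 | (2S,3S)-3-hydroxy-N-methoxy-N,2-dimethylbutanamide | O[C@@H](C)[C@H](C)C(=O)N(C)OC | intermediate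
29 | 2-methylbut-3-en-2-yl (3S)-3-[3-bromo-5-(CbCH2)-4-hydroxy-2,6-bis(triisopropylsilyloxy)phenyl]hexanoate | Oc1c(Br)c(O[Si](C(C)C)(C(C)C)C(C)C)c([C@@H](CCC)CC(=O)OC(C)(C)C=C)c(O[Si](C(C)C)(C(C)C)C(C)C)c1C[C@@H]2C[C@H](C(C)=C)C2(C)C | intermediate
30 | dilithio species of 29 (lithium phenoxide, aryllithium at C4a) | [Li]Oc1c([Li])c(O[Si](C(C)C)(C(C)C)C(C)C)c([C@@H](CCC)CC(=O)OC(C)(C)C=C)c(O[Si](C(C)C)(C(C)C)C(C)C)c1C[C@@H]2C[C@H](C(C)=C)C2(C)C | intermediate
31 | 2-methylbut-3-en-2-yl (3S)-3-[3-(CbCH2)-4-hydroxy-5-[(2S,3S)-3-hydroxy-2-methylbutanoyl]-2,6-bis(triisopropylsilyloxy)phenyl]hexanoate | O[C@@H](C)[C@H](C)C(=O)c1c(O)c(C[C@@H]2C[C@H](C(C)=C)C2(C)C)c(O[Si](C(C)C)(C(C)C)C(C)C)c([C@@H](CCC)CC(=O)OC(C)(C)C=C)c1O[Si](C(C)C)(C(C)C)C(C)C | intermediate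
32 | 2-methylbut-3-en-2-yl (3S)-3-[(2R,3S)-8-(CbCH2)-2,3-dimethyl-4-oxo-5,7-bis(triisopropylsilyloxy)-3,4-dihydro-2H-chromen-6-yl]hexanoate | O=C1c2c(O[Si](C(C)C)(C(C)C)C(C)C)c([C@@H](CCC)CC(=O)OC(C)(C)C=C)c(O[Si](C(C)C)(C(C)C)C(C)C)c(C[C@@H]3C[C@H](C(C)=C)C3(C)C)c2O[C@H](C)[C@@H]1C | intermediate
33 | 2-methylbut-3-en-2-yl (3S)-3-[(2R,3S)-8-(CbCH2)-5,7-dihydroxy-2,3-dimethyl-4-oxo-3,4-dihydro-2H-chromen-6-yl]hexanoate | O=C1c2c(O)c([C@@H](CCC)CC(=O)OC(C)(C)C=C)c(O)c(C[C@@H]3C[C@H](C(C)=C)C3(C)C)c2O[C@H](C)[C@@H]1C | intermediate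
34 | (3S)-3-[(2R,3S)-8-(CbCH2)-5,7-dihydroxy-2,3-dimethyl-4-oxo-3,4-dihydro-2H-chromen-6-yl]hexanoic acid (formed as its carboxylate next to the π-prenylpalladium cation) | O=C1c2c(O)c([C@@H](CCC)CC(=O)O)c(O)c(C[C@@H]3C[C@H](C(C)=C)C3(C)C)c2O[C@H](C)[C@@H]1C | intermediate
35 | (3S)-3-[(2R,3S,8R)-8-{[(1S,3R)-2,2-dimethyl-3-(prop-1-en-2-yl)cyclobutyl]methyl}-5-hydroxy-2,3-dimethyl-8-(3-methylbut-2-en-1-yl)-4,7-dioxo-3,4,7,8-tetrahydro-2H-chromen-6-yl]hexanoic acid | C=C(C)[C@H]1C[C@@H](C[C@@]2(CC=C(C)C)C(=O)C([C@@H](CCC)CC(=O)O)=C(O)C3=C2O[C@H](C)[C@H](C)C3=O)C1(C)C | target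

Total step count: 18. Longest linear sequence: 11 steps (5, 6, 7, 8, 9, 11, 14, 15, 16, 17, 18).

Steps most likely to fail

Step 18. Facial selectivity at C8 may be poor under ligand control, and the π-prenyl cation may partly be captured through C6 or on oxygen. The fallback sets out from 33. Pd(PPh3)4 with morpholine removes the dimethylallyl group and gives seco acid 34, here isolated. EDC·HCl and DMAP close its carboxyl group onto O7, since O5 is tied up in the hydrogen bond to the C4 carbonyl, to give the O7 δ-lactone F1, in which C6 and O7 are blocked and the propyl-bearing stereocentre sits in a ring fused to ring A. The O5 phenoxide of F1 is prenylated at C8, para to O5, with prenyl bromide under chiral phase-transfer catalysis (N-(9-anthracenylmethyl)cinchoninium or -cinchonidinium bromide, with the pseudoenantiomer chosen for the (8R) configuration, CsOH·H2O, toluene, −40 °C) to the C8-prenylated dienone lactone F2. LiOH in THF/H2O at 0 °C opens this vinylogous anhydride and the route is rejoined at 35.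

Step 16. The activated alcohol may undergo β-elimination to the enone, whose oxa-Michael closure would erode the cis relationship of the two methyl groups. The fallback sets out from 29. Bromine–lithium exchange as in step 15 and acylation with N-methoxy-N-methylpropanamide give the propiophenone F3. Heating with N,N-dimethylacetamide dimethyl acetal in toluene closes the 2,3-dimethylchromone F4. Asymmetric 1,4-reduction with a copper hydride catalyst (Cu(OAc)2, DTBM-SEGPHOS as the enantiomer that leads to the (2R) product, (EtO)2MeSiH, t-BuOH, toluene) should deliver hydride to C2 and protonate C3 anti to the new C2 methyl group, giving the cis-chromanone and rejoining the route at 32.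

Step 15. The alkyllithium may attack the ester, a silyl group may migrate to the lithiated carbon, or the hindered aryllithium may add too slowly to the amide. The fallback sets out from 25 and uses 27. Silylation of 27 (t-BuMe2SiCl, imidazole) gives methyl (2S,3S)-3-(tert-butyldimethylsilyloxy)-2-methylbutanoate F5, and LiOH gives (2S,3S)-3-(tert-butyldimethylsilyloxy)-2-methylbutanoic acid F6. Steglich esterification (EDC·HCl, DMAP) of phenol 25 with F6 gives the aryl ester F7. Photo-Fries rearrangement (hν 254 nm, hexane) moves the acyl group to C4a, the only open ortho position, and gives the silyl-protected hydroxy ketone F8. Camphorsulfonic acid in MeOH removes the alkyl silyl ether and the route is rejoined at 31.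

Further compounds
F1 | step 18 | O7 δ-lactone of seco acid 34 | O=C1c2c(O)c3c(OC(=O)C[C@@H]3CCC)c(C[C@@H]4C[C@H](C(C)=C)C4(C)C)c2O[C@H](C)[C@@H]1C
F2 | step 18 | C8-prenylated dienone lactone (C8 configured as in 35) | C=C(C)[C@H]1C[C@@H](C[C@@]2(CC=C(C)C)C3=C([C@@H](CCC)CC(=O)O3)C(=O)C4=C2O[C@H](C)[C@H](C)C4=O)C1(C)C
F3 | step 16 | 2-methylbut-3-en-2-yl (3S)-3-[3-(CbCH2)-4-hydroxy-5-propanoyl-2,6-bis(triisopropylsilyloxy)phenyl]hexanoate | CCC(=O)c1c(O)c(C[C@@H]2C[C@H](C(C)=C)C2(C)C)c(O[Si](C(C)C)(C(C)C)C(C)C)c([C@@H](CCC)CC(=O)OC(C)(C)C=C)c1O[Si](C(C)C)(C(C)C)C(C)C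
F4 | step 16 | 2-methylbut-3-en-2-yl (3S)-3-[8-(CbCH2)-2,3-dimethyl-4-oxo-5,7-bis(triisopropylsilyloxy)-4H-chromen-6-yl]hexanoate | CC1=C(C)C(=O)c2c(O[Si](C(C)C)(C(C)C)C(C)C)c([C@@H](CCC)CC(=O)OC(C)(C)C=C)c(O[Si](C(C)C)(C(C)C)C(C)C)c(C[C@@H]3C[C@H](C(C)=C)C3(C)C)c2O1
F5 | step 15 | methyl (2S,3S)-3-(tert-butyldimethylsilyloxy)-2-methylbutanoate | CC(C)(C)[Si](C)(C)O[C@@H](C)[C@H](C)C(=O)OC
F6 | step 15 | (2S,3S)-3-(tert-butyldimethylsilyloxy)-2-methylbutanoic acid | CC(C)(C)[Si](C)(C)O[C@@H](C)[C@H](C)C(=O)O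
F7 | step 15 | aryl ester of phenol 25 with acid F6 | CC(C)(C)[Si](C)(C)O[C@@H](C)[C@H](C)C(=O)Oc1cc(O[Si](C(C)C)(C(C)C)C(C)C)c([C@@H](CCC)CC(=O)OC(C)(C)C=C)c(O[Si](C(C)C)(C(C)C)C(C)C)c1C[C@@H]2C[C@H](C(C)=C)C2(C)C
F8 | step 15 | tert-butyldimethylsilyl ether of hydroxy ketone 31 | CC(C)(C)[Si](C)(C)O[C@@H](C)[C@H](C)C(=O)c1c(O)c(C[C@@H]2C[C@H](C(C)=C)C2(C)C)c(O[Si](C(C)C)(C(C)C)C(C)C)c([C@@H](CCC)CC(=O)OC(C)(C)C=C)c1O[Si](C(C)C)(C(C)C)C(C)C
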